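Ring B of the 1,2-dihydronaphthalene (C1 aryl-bearing CH, C2 formyl-bearing CH, C3 alkene carbon carrying the C9 hydroxymethyl, C4 alkene CH, C4a and C8a the ring A fusion carbons) is opened at C4–C4a. The key step exploits that C4 is an unsubstituted alkene CH on ring A while C3 carries C9: a 6-endo Mizoroki–Heck arylation of a 2-substituted acrylate forms C4–C4a, closes ring B and leaves the C3=C4 enoate in one operation. Its precursor is a 2-methylenesuccinate (C2 methyl ester, C3 tert-butyl ester) whose C1 carries both aryl groups, ring A brominated at C4a; C1 is set by rhodium-catalysed asymmetric arylation and C2 is equilibrated to trans after ring closure.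

Key step: step 7

Remarks. ArA = 2-bromo-4-methoxy-5-(triisopropylsilyloxy)phenyl (ring A, Br on C4a). ArC = 3-methoxy-4-(triisopropylsilyloxy)phenyl (ring C). Names of 15–23 use the core numbering above.
The enolate alkylation of step 5 is not expected to control C2. Compounds 10–15 are therefore carried as C2 epimer pairs with C1 fixed as S (12 and 13 are also epimeric at the aminomethyl carbon). C2 is fixed as R, trans to the C1 aryl group, in step 7.
Assumption: the target is taken as the open γ-hydroxy aldehyde (1S,2R). In this trans series, closure of C9–OH onto the C2 carbonyl would force both substituents of ring B pseudo-equatorial and is not expected to dominate.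

Step 1
Reactants: 1 6-bromoisovanillin (2-bromo-5-hydroxy-4-methoxybenzaldehyde)
Product: 2 2-bromo-4-methoxy-5-(triisopropylsilyloxy)benzaldehyde
Conditions: TIPSCl, imidazole, DMF, 25 °C
Reagents that add atoms: chlorotriisopropylsilane (TIPSCl), CC(C)[Si](Cl)(C(C)C)C(C)C
Why: Phenol O-silylation gives a robust aryl silyl ether that removes the acidic OH before the enolate steps and tolerates the later amine, acid and hydride reagents.

Step 2
Reactants: 2 2-bromo-4-methoxy-5-(triisopropylsilyloxy)benzaldehyde; 3 methyl (triphenylphosphoranylidene)acetate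
Product: 4 methyl (E)-3-ArA-prop-2-enoate
Conditions: toluene, 80 °C
Reagents that add atoms: none
Why: Wittig olefination with a stabilised ylide gives the E-cinnamate under neutral conditions that leave the aryl bromide and the silyl ether untouched.

Step 3
Reactants: 5 4-hydroxy-3-methoxyphenylboronic acid pinacol ester
Product: 6 2-ArC-4,4,5,5-tetramethyl-1,3,2-dioxaborolane
Conditions: TIPSCl, imidazole, DMF, 25 °C
Reagents that add atoms: chlorotriisopropylsilane (TIPSCl), CC(C)[Si](Cl)(C(C)C)C(C)C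
Why: Phenol O-silylation delivers ring C already protected for the enolate chemistry and avoids an electron-rich phenoxide boronate that is prone to protodeboronation.

Step 4
Reactants: 4 methyl (E)-3-ArA-prop-2-enoate; 6 2-ArC-4,4,5,5-tetramethyl-1,3,2-dioxaborolane
Product: 7 methyl (3S)-3-ArA-3-ArC-propanoate
Conditions: [Rh(OH)((R)-BINAP)]2 (3 mol%), dioxane/H2O 10:1, 50 °C
Reagents that add atoms: none
Why: Hayashi–Miyaura asymmetric 1,4-addition, in which the aryl group of 6 passes from boron to the hydroxo-rhodium complex, the aryl–rhodium species inserts the E-enoate and water protonates the rhodium enolate; C1 is set as S because the (R)-BINAP complex exposes only one enantioface of the enoate (accepted quadrant model for this ligand), and the aryl bromide and silyl ethers are inert under these base-free conditions.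

Step 5
Reactants: 7 methyl (3S)-3-ArA-3-ArC-propanoate; 8 tert-butyl bromoacetate
Product: 10 4-tert-butyl 1-methyl 2-[(S)-ArA(ArC)methyl]butanedioate (C2 epimers), via lithium enolate 9 (not isolated)
Conditions: LiN(i-Pr)2, THF, −78 °C; then 8, DMPU, −78 → −30 °C
Reagents that add atoms: none
Why: Ester enolate alkylation (SN2) with the activated primary bromide forms the C2–C3 bond; C2 arises under weak 1,2-induction from C1 as an epimer pair, which is accepted because C2 is equilibrated in step 7.

Step 6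
Reactants: 10 4-tert-butyl 1-methyl 2-[(S)-ArA(ArC)methyl]butanedioate (C2 epimers)
Product: 14 1-tert-butyl 4-methyl 2-methylidene-3-[(S)-ArA(ArC)methyl]butanedioate (C2 epimers), via lithium enolate 11 (not isolated), via Mannich amine 12 (not isolated), via ammonium iodide 13 (not isolated)
Conditions: LiN(i-Pr)2, THF, −78 °C; dimethylmethyleneiminium iodide, −78 → 0 °C; MeI, MeOH, 25 °C; aq. NaHCO3, CH2Cl2, 25 °C
Reagents that add atoms: dimethylmethyleneiminium iodide, C=[N+](C)C.[I-]
Why: Eschenmoser methylenation (Mannich reaction of the ester enolate, N-methylation, E1cB loss of trimethylamine), in which the amide base should remove a proton from the unhindered C3 methylene in preference to the C2 methine shielded by the diarylmethyl group, and bicarbonate is too weak to move the new double bond.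

Step 7
Reactants: 14 1-tert-butyl 4-methyl 2-methylidene-3-[(S)-ArA(ArC)methyl]butanedioate (C2 epimers)
Product: 16 trans (1S,2R) 3-tert-butyl 2-methyl 1-ArC-1,2-dihydronaphthalene-2,3-dicarboxylate, via cyclised diester 15 (not isolated)
Conditions: Pd(OAc)2 (10 mol%), P(o-tol)3 (25 mol%), i-Pr2NEt, MeCN, 85 °C; silica plug; then DBU (0.5 equiv), toluene, 60 °C
Reagents that add atoms: none
Why: Zerovalent palladium formed from Pd(OAc)2 and P(o-tol)3 inserts into the C4a–Br bond, the arylpalladium bromide adds syn across the 2-substituted acrylate with the aryl carbon going to the terminal CH2 (C4) and palladium to the ester-bearing C3, and syn β-hydride elimination of a C4 hydrogen releases the C3=C4 enoate while the amine takes up HBr. The closest known reaction type is the intramolecular Mizoroki–Heck arylation of Morita–Baylis–Hillman-type 2-substituted acrylates, which cyclise in the endo mode. Ring B closes 6-endo-trig, both alkene carbons ending inside the new ring. The C–C bond formation creates no stereocentre: C1 is carried unchanged from step 4, and C2, an enolisable allylic α-ester CH, is then equilibrated by DBU to the trans (1S,2R) diester, in which the C1 aryl and C2 ester groups are both pseudo-axial and escape the peri and allylic strain of the cis isomer. The step needs endo over 5-exo closure and C4–H over C2–H elimination; the polarised acrylate and its α-substituent send the aryl group to the unsubstituted terminus (exo attack would build a quaternary carbon bearing a neopentyl palladium with no β-hydrogen), and elimination towards C4 gives the alkene conjugated with ring A and the ester. Only ring A carries the halide, so ring C cannot take part, and the hindered amine is chosen so that the methylene double bond is not moved into conjugation before cyclisation.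

Step 8
Reactants: 16 trans (1S,2R) 3-tert-butyl 2-methyl 1-ArC-1,2-dihydronaphthalene-2,3-dicarboxylate
Product: 17 (1S,2R) 2-(methoxycarbonyl)-1-ArC-1,2-dihydronaphthalene-3-carboxylic acid
Conditions: CF3CO2H/CH2Cl2 (1:4), 0 → 25 °C
Reagents that add atoms: none
Why: Acidolysis of the tert-butyl ester (E1 loss of isobutene) frees only the conjugated C9 carboxyl and leaves the methyl ester, the aryl silyl ethers and both stereocentres untouched.

Step 9
Reactants: 17 (1S,2R) 2-(methoxycarbonyl)-1-ArC-1,2-dihydronaphthalene-3-carboxylic acid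
Product: 19 methyl (1S,2R) 3-(hydroxymethyl)-1-ArC-1,2-dihydronaphthalene-2-carboxylate, via mixed anhydride 18 (not isolated)
Conditions: i-BuOCOCl, N-methylmorpholine, THF, −15 °C; then NaBH4, THF/H2O, 0 °C
Reagents that add atoms: none
Why: Mixed carbonic anhydride reduction, in which only the activated C9 carboxyl is reduced by NaBH4 (1,2-hydride addition) to the allylic alcohol while the unactivated C2 methyl ester is inert, and the pseudo-axial C2 ester of the trans isomer is held away from the new hydroxyl so that lactonisation should not compete.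

Step 10
Reactants: 19 methyl (1S,2R) 3-(hydroxymethyl)-1-ArC-1,2-dihydronaphthalene-2-carboxylate
Product: 20 methyl (1S,2R) 3-[(tert-butyldimethylsilyloxy)methyl]-1-ArC-1,2-dihydronaphthalene-2-carboxylate
Conditions: TBSCl, imidazole, DMF, 25 °C
Reagents that add atoms: tert-butylchlorodimethylsilane (TBSCl), CC(C)(C)[Si](C)(C)Cl
Why: Silyl ether formation on the primary allylic alcohol keeps C9–OH from being oxidised in step 12 and from closing onto the C2 carbonyl.

Step 11
Reactants: 20 methyl (1S,2R) 3-[(tert-butyldimethylsilyloxy)methyl]-1-ArC-1,2-dihydronaphthalene-2-carboxylate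
Product: 21 (1S,2R) 3-[(tert-butyldimethylsilyloxy)methyl]-2-(hydroxymethyl)-1-ArC-1,2-dihydronaphthalene
Conditions: i-Bu2AlH (3 equiv), CH2Cl2, −78 → 0 °C; aq. potassium sodium tartrate
Reagents that add atoms: none
Why: Ester reduction with excess i-Bu2AlH to the primary alcohol avoids an uncertain partial reduction, and the silyl ethers and the trisubstituted alkene are inert at low temperature.

Step 12
Reactants: 21 (1S,2R) 3-[(tert-butyldimethylsilyloxy)methyl]-2-(hydroxymethyl)-1-ArC-1,2-dihydronaphthalene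
Product: 22 (1S,2R) 3-[(tert-butyldimethylsilyloxy)methyl]-1-ArC-1,2-dihydronaphthalene-2-carbaldehyde
Conditions: Dess–Martin periodinane, NaHCO3, CH2Cl2, 0 → 25 °C
Reagents that add atoms: none
Why: Dess–Martin oxidation under bicarbonate buffering gives the α-branched β,γ-unsaturated aldehyde without the base or heat that could epimerise C2 or move the C3=C4 double bond.

Step 13
Reactants: 22 (1S,2R) 3-[(tert-butyldimethylsilyloxy)methyl]-1-ArC-1,2-dihydronaphthalene-2-carbaldehyde
Product: 23 (1S,2R)-7-hydroxy-1-(4-hydroxy-3-methoxyphenyl)-3-(hydroxymethyl)-6-methoxy-1,2-dihydronaphthalene-2-carbaldehyde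
Conditions: Bu4NF, AcOH (1:1), THF, 0 → 25 °C
Reagents that add atoms: none
Why: Fluoride-mediated desilylation buffered with acetic acid removes the two aryl triisopropylsilyl ethers and the alkyl silyl ether while keeping the phenoxide concentration low, so the enolisable C2 aldehyde should keep its trans (1S,2R) configuration.

Compound list
1 | 6-bromoisovanillin (2-bromo-5-hydroxy-4-methoxybenzaldehyde) | COc1cc(Br)c(C=O)cc1O | starting material
2 | 2-bromo-4-methoxy-5-(triisopropylsilyloxy)benzaldehyde | COc1cc(Br)c(C=O)cc1O[Si](C(C)C)(C(C)C)C(C)C | intermediate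
3 | methyl (triphenylphosphoranylidene)acetate | COC(=O)C=P(c1ccccc1)(c1ccccc1)c1ccccc1 | starting material
4 | methyl (E)-3-[2-bromo-4-methoxy-5-(triisopropylsilyloxy)phenyl]prop-2-enoate | COC(=O)/C=C/c1cc(O[Si](C(C)C)(C(C)C)C(C)C)c(OC)cc1Br | intermediate
5 | 4-hydroxy-3-methoxyphenylboronic acid pinacol ester | COc1cc(B2OC(C)(C)C(C)(C)O2)ccc1O | starting material
6 | 2-[3-methoxy-4-(triisopropylsilyloxy)phenyl]-4,4,5,5-tetramethyl-1,3,2-dioxaborolane | COc1cc(B2OC(C)(C)C(C)(C)O2)ccc1O[Si](C(C)C)(C(C)C)C(C)C | intermediate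
7 | methyl (3S)-3-[2-bromo-4-methoxy-5-(triisopropylsilyloxy)phenyl]-3-[3-methoxy-4-(triisopropylsilyloxy)phenyl]propanoate | COc1cc([C@@H](c2cc(O[Si](C(C)C)(C(C)C)C(C)C)c(OC)cc2Br)CC(=O)OC)ccc1O[Si](C(C)C)(C(C)C)C(C)C | intermediate
8 | tert-butyl bromoacetate | CC(C)(C)OC(=O)CBr | starting material
9 | lithium enolate of methyl ester 7 (lithium 1-methoxy-3-ArA-3-ArC-prop-1-en-1-olate, 3S) | COc1cc([C@@H](c2cc(O[Si](C(C)C)(C(C)C)C(C)C)c(OC)cc2Br)C=C(OC)O[Li])ccc1O[Si](C(C)C)(C(C)C)C(C)C | intermediate (not isolated)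
10 | 4-tert-butyl 1-methyl 2-[(S)-ArA(ArC)methyl]butanedioate, both C2 epimers | COc1cc([C@@H](c2cc(O[Si](C(C)C)(C(C)C)C(C)C)c(OC)cc2Br)C(CC(=O)OC(C)(C)C)C(=O)OC)ccc1O[Si](C(C)C)(C(C)C)C(C)C | intermediate
11 | lithium enolate of the tert-butyl ester of 10 (enolised at the C3 methylene), both C2 epimers | COc1cc([C@@H](c2cc(O[Si](C(C)C)(C(C)C)C(C)C)c(OC)cc2Br)C(C=C(O[Li])OC(C)(C)C)C(=O)OC)ccc1O[Si](C(C)C)(C(C)C)C(C)C | intermediate (not isolated)
12 | 4-tert-butyl 1-methyl 2-[(S)-ArA(ArC)methyl]-3-[(dimethylamino)methyl]butanedioate, diastereomer mixture at C2 and C3 | COc1cc([C@@H](c2cc(O[Si](C(C)C)(C(C)C)C(C)C)c(OC)cc2Br)C(C(CN(C)C)C(=O)OC(C)(C)C)C(=O)OC)ccc1O[Si](C(C)C)(C(C)C)C(C)C | intermediate (not isolated)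
13 | 4-tert-butyl 1-methyl 2-[(S)-ArA(ArC)methyl]-3-[(trimethylammonio)methyl]butanedioate iodide, diastereomer mixture at C2 and C3 | COc1cc([C@@H](c2cc(O[Si](C(C)C)(C(C)C)C(C)C)c(OC)cc2Br)C(C(C[N+](C)(C)C)C(=O)OC(C)(C)C)C(=O)OC)ccc1O[Si](C(C)C)(C(C)C)C(C)C.[I-] | intermediate (not isolated)
14 | 1-tert-butyl 4-methyl 2-methylidene-3-[(S)-ArA(ArC)methyl]butanedioate, both epimers at the methyl ester-bearing carbon (core C2) | COc1cc([C@@H](c2cc(O[Si](C(C)C)(C(C)C)C(C)C)c(OC)cc2Br)C(C(=O)OC)C(=C)C(=O)OC(C)(C)C)ccc1O[Si](C(C)C)(C(C)C)C(C)C | intermediate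
15 | 3-tert-butyl 2-methyl (1S)-6-methoxy-1-[3-methoxy-4-(triisopropylsilyloxy)phenyl]-7-(triisopropylsilyloxy)-1,2-dihydronaphthalene-2,3-dicarboxylate, cis and trans at C2 | COc1cc([C@H]2c3cc(O[Si](C(C)C)(C(C)C)C(C)C)c(OC)cc3C=C(C(=O)OC(C)(C)C)C2C(=O)OC)ccc1O[Si](C(C)C)(C(C)C)C(C)C | intermediate (not isolated)
16 | 3-tert-butyl 2-methyl (1S,2R)-6-methoxy-1-[3-methoxy-4-(triisopropylsilyloxy)phenyl]-7-(triisopropylsilyloxy)-1,2-dihydronaphthalene-2,3-dicarboxylate (1,2-trans) | COc1cc([C@H]2c3cc(O[Si](C(C)C)(C(C)C)C(C)C)c(OC)cc3C=C(C(=O)OC(C)(C)C)[C@@H]2C(=O)OC)ccc1O[Si](C(C)C)(C(C)C)C(C)C | intermediate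
17 | (1S,2R)-6-methoxy-2-(methoxycarbonyl)-1-[3-methoxy-4-(triisopropylsilyloxy)phenyl]-7-(triisopropylsilyloxy)-1,2-dihydronaphthalene-3-carboxylic acid | COc1cc([C@H]2c3cc(O[Si](C(C)C)(C(C)C)C(C)C)c(OC)cc3C=C(C(=O)O)[C@@H]2C(=O)OC)ccc1O[Si](C(C)C)(C(C)C)C(C)C | intermediate
18 | mixed isobutyl carbonic anhydride of acid 17 (1S,2R) | COc1cc([C@H]2c3cc(O[Si](C(C)C)(C(C)C)C(C)C)c(OC)cc3C=C(C(=O)OC(=O)OCC(C)C)[C@@H]2C(=O)OC)ccc1O[Si](C(C)C)(C(C)C)C(C)C | intermediate (not isolated)
19 | methyl (1S,2R)-3-(hydroxymethyl)-6-methoxy-1-[3-methoxy-4-(triisopropylsilyloxy)phenyl]-7-(triisopropylsilyloxy)-1,2-dihydronaphthalene-2-carboxylate | COc1cc([C@H]2c3cc(O[Si](C(C)C)(C(C)C)C(C)C)c(OC)cc3C=C(CO)[C@@H]2C(=O)OC)ccc1O[Si](C(C)C)(C(C)C)C(C)C | intermediate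
20 | methyl (1S,2R)-3-[(tert-butyldimethylsilyloxy)methyl]-6-methoxy-1-[3-methoxy-4-(triisopropylsilyloxy)phenyl]-7-(triisopropylsilyloxy)-1,2-dihydronaphthalene-2-carboxylate | COc1cc([C@H]2c3cc(O[Si](C(C)C)(C(C)C)C(C)C)c(OC)cc3C=C(CO[Si](C)(C)C(C)(C)C)[C@@H]2C(=O)OC)ccc1O[Si](C(C)C)(C(C)C)C(C)C | intermediate
21 | [(1S,2R)-3-[(tert-butyldimethylsilyloxy)methyl]-6-methoxy-1-[3-methoxy-4-(triisopropylsilyloxy)phenyl]-7-(triisopropylsilyloxy)-1,2-dihydronaphthalen-2-yl]methanol | COc1cc([C@H]2c3cc(O[Si](C(C)C)(C(C)C)C(C)C)c(OC)cc3C=C(CO[Si](C)(C)C(C)(C)C)[C@@H]2CO)ccc1O[Si](C(C)C)(C(C)C)C(C)C | intermediate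
22 | (1S,2R)-3-[(tert-butyldimethylsilyloxy)methyl]-6-methoxy-1-[3-methoxy-4-(triisopropylsilyloxy)phenyl]-7-(triisopropylsilyloxy)-1,2-dihydronaphthalene-2-carbaldehyde | COc1cc([C@H]2c3cc(O[Si](C(C)C)(C(C)C)C(C)C)c(OC)cc3C=C(CO[Si](C)(C)C(C)(C)C)[C@@H]2C=O)ccc1O[Si](C(C)C)(C(C)C)C(C)C | intermediate
23 | (1S,2R)-7-hydroxy-1-(4-hydroxy-3-methoxyphenyl)-3-(hydroxymethyl)-6-methoxy-1,2-dihydronaphthalene-2-carbaldehyde (1,2-trans) | COc1cc([C@H]2c3cc(O)c(OC)cc3C=C(CO)[C@@H]2C=O)ccc1O | target

Total step count: 13. Longest linear sequence: 12 steps (steps 1, 2 and 4–13; step 3 prepares the boronate branch).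

Steps most likely to fail

First, step 7. The cyclisation may close in the 5-exo mode, the methylene double bond may be shifted into conjugation by the base before palladium reacts, or the C–Br bond may simply be reduced. Ring B would then be closed by ring-closing metathesis, which forms the same C3=C4 alkene from the other side. The fallback sets out from 10. Stille coupling with tributyl(vinyl)stannane (Pd(PPh3)4, toluene, 100 °C) would replace the bromide by a vinyl group and give the vinylarene succinate F1. The methylenation protocol of step 6 would then take it through its lithium enolate F2, the Mannich amine F3 and the ammonium iodide F4 to the styrene–acrylate diene F5. The second-generation Grubbs catalyst RuCl2(=CHPh)(H2IMes)(PCy3) in toluene at 80 °C would join the vinyl CH to C3 with loss of ethene. This comes back to the route at 15, which is equilibrated with DBU to 16 as in step 7.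

Second, step 4. Insertion into the hindered ortho-bromocinnamate may be slow enough for protodeboronation of the arylboronate to win, or enantiofacial control may be incomplete. C1 would then be set under auxiliary control. The fallback sets out from 2. A Horner–Wadsworth–Emmons reaction with (R)-3-[(diethoxyphosphoryl)acetyl]-4-phenyl-1,3-oxazolidin-2-one (LiCl, i-Pr2NEt, MeCN) would give the N-enoyl oxazolidinone F6. Commercial 4-bromo-2-methoxyphenol would be silylated (TIPSCl, imidazole) to the aryl bromide F7 and converted with Mg in THF into the Grignard reagent F8. Copper-mediated conjugate addition (CuBr·SMe2, THF, −40 °C) to the chelated s-cis enoyl imide, anti to the 4-phenyl group, would give the (3S) adduct F9. Methanolysis with MeOMgBr (from MeMgBr in MeOH, 0 °C) would release the auxiliary and come back to the route at 7.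

Third, step 6. Enolisation may take place at the C2 methine instead of the C3 methylene, so that the aminomethyl group ends up on the wrong carbon. The C2 carboxyl would then be masked as a carboxylate, which cannot be enolised competitively. The fallback sets out from 10. Selective cleavage of the methyl ester with Me3SnOH (1,2-dichloroethane, 80 °C) would give the half acid F10. Two equivalents of LiN(i-Pr)2 (THF, −78 °C) would form the carboxylate ester enolate F11, whose only enolate carbon is the methylene next to the tert-butyl ester. Dimethylmethyleneiminium iodide would give the amino acid F12. MeI with KHCO3 in DMF would methylate both the nitrogen and the carboxylate; this comes back to the route at 13, which eliminates trimethylamine to 14.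

Further compounds
F1 | step 7 | 4-tert-butyl 1-methyl 2-{(S)-[2-ethenyl-4-methoxy-5-(triisopropylsilyloxy)phenyl](ArC)methyl}butanedioate, C2 epimers | COc1cc([C@@H](c2cc(O[Si](C(C)C)(C(C)C)C(C)C)c(OC)cc2C=C)C(CC(=O)OC(C)(C)C)C(=O)OC)ccc1O[Si](C(C)C)(C(C)C)C(C)C
F2 | step 7 | lithium enolate of the tert-butyl ester of F1 | COc1cc([C@@H](c2cc(O[Si](C(C)C)(C(C)C)C(C)C)c(OC)cc2C=C)C(C=C(O[Li])OC(C)(C)C)C(=O)OC)ccc1O[Si](C(C)C)(C(C)C)C(C)C
F3 | step 7 | 3-[(dimethylamino)methyl] derivative of F1 (Mannich amine) | COc1cc([C@@H](c2cc(O[Si](C(C)C)(C(C)C)C(C)C)c(OC)cc2C=C)C(C(CN(C)C)C(=O)OC(C)(C)C)C(=O)OC)ccc1O[Si](C(C)C)(C(C)C)C(C)C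
F4 | step 7 | 3-[(trimethylammonio)methyl] derivative of F1, iodide | COc1cc([C@@H](c2cc(O[Si](C(C)C)(C(C)C)C(C)C)c(OC)cc2C=C)C(C(C[N+](C)(C)C)C(=O)OC(C)(C)C)C(=O)OC)ccc1O[Si](C(C)C)(C(C)C)C(C)C.[I-]
F5 | step 7 | 1-tert-butyl 4-methyl 2-methylidene-3-{(S)-[2-ethenyl-4-methoxy-5-(triisopropylsilyloxy)phenyl](ArC)methyl}butanedioate, C2 epimers | COc1cc([C@@H](c2cc(O[Si](C(C)C)(C(C)C)C(C)C)c(OC)cc2C=C)C(C(=O)OC)C(=C)C(=O)OC(C)(C)C)ccc1O[Si](C(C)C)(C(C)C)C(C)C
F6 | step 4 | (4R)-3-[(2E)-3-ArA-prop-2-enoyl]-4-phenyl-1,3-oxazolidin-2-one | COc1cc(Br)c(/C=C/C(=O)N2C(=O)OC[C@H]2c2ccccc2)cc1O[Si](C(C)C)(C(C)C)C(C)C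
F7 | step 4 | 4-bromo-2-methoxy-1-(triisopropylsilyloxy)benzene | COc1cc(Br)ccc1O[Si](C(C)C)(C(C)C)C(C)C
F8 | step 4 | [3-methoxy-4-(triisopropylsilyloxy)phenyl]magnesium bromide | COc1cc([Mg]Br)ccc1O[Si](C(C)C)(C(C)C)C(C)C
F9 | step 4 | (4R)-3-[(3S)-3-ArA-3-ArC-propanoyl]-4-phenyl-1,3-oxazolidin-2-one | COc1cc([C@@H](c2cc(O[Si](C(C)C)(C(C)C)C(C)C)c(OC)cc2Br)CC(=O)N2C(=O)OC[C@H]2c2ccccc2)ccc1O[Si](C(C)C)(C(C)C)C(C)C
F10 | step 6 | 4-tert-butoxy-4-oxo-2-[(S)-ArA(ArC)methyl]butanoic acid, C2 epimers | COc1cc([C@@H](c2cc(O[Si](C(C)C)(C(C)C)C(C)C)c(OC)cc2Br)C(CC(=O)OC(C)(C)C)C(=O)O)ccc1O[Si](C(C)C)(C(C)C)C(C)C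
F11 | step 6 | dilithium carboxylate ester enolate of F10 | COc1cc([C@@H](c2cc(O[Si](C(C)C)(C(C)C)C(C)C)c(OC)cc2Br)C(C=C(O[Li])OC(C)(C)C)C(=O)O[Li])ccc1O[Si](C(C)C)(C(C)C)C(C)C
F12 | step 6 | 4-tert-butoxy-3-[(dimethylamino)methyl]-4-oxo-2-[(S)-ArA(ArC)methyl]butanoic acid | COc1cc([C@@H](c2cc(O[Si](C(C)C)(C(C)C)C(C)C)c(OC)cc2Br)C(C(CN(C)C)C(=O)OC(C)(C)C)C(=O)O)ccc1O[Si](C(C)C)(C(C)C)C(C)C
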